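**Remark on the chemistry:** compound 13 is written as the keto aldehyde although it should exist largely as its chelated enol. All chiral intermediates are racemic, and one enantiomer is drawn where a relative configuration matters.

## Analysis of the target

Compound 16 is an isoflavone: a 4H-chromen-4-one (benzo ring A fused to pyranone ring C) with ring B on C3, and it has no stereocentre. Ring A carries four contiguous oxygens (O1 at C8a, OH at C8 and C7, OMe at C6) and only C5 is unsubstituted. Ring B carries 3'-OH, 4'-OMe and 5'-OMe. The 7,8-catechol next to a methoxy group is easily oxidised to an o-quinone in air under basic conditions, and hydroxide can open the pyranone at C2, so the free phenols should appear last and under neutral or acidic conditions. The difficulty is regiochemical: which of the four ring A oxygens is methylated, which of the three ring B oxygens is free, and how ring B is placed on C3 and not on C2. The strategy rests on the fact that C3 carries both ring B and the C4 carbonyl while C2 is at the aldehyde oxidation level. The chain C2–C3–C4 is therefore a masked 2-aryl-3-oxopropanal, which is what a 1,2-aroyl shift in a chalcone epoxide delivers when ring B sits on the benzylic epoxide carbon. One caveat is built into the plan: the 4'-methoxy group is para to C1' but is flanked by two oxygens, so it is twisted out of conjugation and ring B is a weaker cation-stabilising group than a simple 4-methoxyphenyl ring.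

## Retrosynthetic reasoning

**16 back to 13.** The O1–C2 bond is cut first. The C2=C3 double bond of 16 comes from dehydration of the cyclic hemiacetal 15, which is the ring-chain tautomer of the tetraphenol keto aldehyde 14. Masking the four phenols of 14 as benzyl ethers gives 13. This disconnection is chosen because the ring closure needs no reagent, has no regiochemical choice, and lets the oxidation-sensitive catechol appear only in the last operation. The forward reaction has to remove four benzyl groups by hydrogenolysis without touching the aldehyde, then dehydrate with acid.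

**13 back to 12.** The C3–C4 bond is cut by running the 1,2-aroyl shift backwards: the aroyl group returns from C3 to C2 and the aldehyde oxygen becomes the epoxide oxygen of 12. This is the only disconnection that puts ring B on C3 while starting from a chalcone, and it supplies C2 already as an aldehyde. In the forward direction a Lewis acid must open the epoxide at the carbon bearing ring B, and the aroyl group must migrate in preference to hydride.

**12 back to 11.** The two epoxide C–O bonds are cut to give the enone 11. Nucleophilic epoxidation of an E-enone gives the trans epoxide, and both stereocentres are erased later, so no asymmetric control is needed.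

**11 back to 7 and 9.** The Cα=Cβ bond is cut by a Claisen–Schmidt disconnection through aldol 10. This splits the molecule into a ring A methyl ketone 7 and a ring B aldehyde 9 of similar size.

**7 back to 1 and 2.** The 2-O-benzyl group is removed to give 6, the 5-O-methyl group to give 5, and the C5–O bond is cut by an Elbs disconnection (through aryl sulfate 4) to give 3. Compound 3 comes from 1 and two equivalents of 2. The acetyl group of 1 does the regiochemical work. It chelates the 2-hydroxyl, so only O3 and O4 are benzylated. The single free phenol of 3 then directs hydroxylation to its para position C5. The new 5-hydroxyl is methylated in preference to the chelated one. C5 of the ketone becomes C6 of 16, so the methoxy group ends up in the right place.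

**9 back to 8 and 2.** The benzyl ether is cut. Compound 8 already has the ring B pattern of 16 with the correct oxygen free, so one benzylation is enough.

## Alternatives that were turned down

Alternative 1: Ring A itself is disconnected, at C4a–C8a.
- Key step: the product would be phenol A1, 6-[2-(3-benzyloxy-4,5-dimethoxyphenyl)-1-(tert-butyldimethylsilyloxy)ethyl]-4-methoxy-2,3-di(propan-2-yloxy)phenol. It would come from heating cyclobutenone A2, made from squarate ester A3 by 1,2-addition of a lithiated ring B-bearing alkene and O-methylation. Four-electron ring opening gives dienylketene A4, and six-electron closure onto the alkene terminus followed by tautomerisation gives A1.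
- For: every ring A oxygen is placed by construction and carries its own protecting group. On this point the alternative is stronger than the chosen route, which brings in O6 by an Elbs oxidation of moderate efficiency. The key step is thermal and needs no reagent.
- Against: A1 is far from 16. The silyl ether must be removed, the carbinol oxidised, a one-carbon electrophile added to close ring C, and the isopropyl and benzyl ethers removed in two different operations while three methyl ethers survive. The alkenyl side chain has to be made as a defined vinyl-metal species in several steps, and the stereocentres of A2 are made only to be destroyed.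
- Comparison: the chosen route is clearly shorter, starts ring A from a cheap aromatic with three oxygens in place, and creates C2 at the right oxidation level.

Alternative 2: Three bonds of ring C (C4a–C4, C4–C3, O1–C2) are disconnected at once.
- Key step: the product would be isoflavanone A5, 7,8-bis(benzyloxy)-3-(3-benzyloxy-4,5-dimethoxyphenyl)-6-methoxychroman-4-one. Iodophenol A6, carbon monoxide A7 and 1-arylvinylboronate A8 would be joined by Pd(OAc)2 with a bisphosphine and K2CO3 to give aryl vinyl ketone A9, whose phenoxide adds to the enone terminus.
- For: convergence. Ring C is assembled in one flask from two fragments of similar size, and in steps after fragment preparation this alternative is stronger than the chosen route.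
- Against: A6 needs the same tetraoxygenated pattern as ketone 7 but lacks the acetyl group that steers the phenol chemistry. It is an electron-rich, doubly ortho-substituted aryl iodide, so oxidative addition to zerovalent palladium is slow and direct coupling without carbonyl insertion competes. A8 is prone to protodeboronation. A5 is one oxidation level too low, so C2–C3 must be dehydrogenated in a substrate with three oxidisable benzyl ethers before deprotection.
- Comparison: the chosen route needs no oxidation after ring closure, and each of its steps is of a type known for this substrate class.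

Alternative 3: The aryl ether bond O1–C8a is disconnected, and is formed by oxidative C–H functionalisation.
- Key step: the product would be isoflavone A10, 3-(3-benzyloxy-4,5-dimethoxyphenyl)-7,8-dihydroxy-6-methoxychromen-4-one. Anodic oxidation of catechol A11 would give o-quinone A12, the enol oxygen would add to the ring carbon between the acyl-bearing carbon and the C8 oxygen-bearing carbon, and the adduct would re-aromatise. One hydrogenolysis would then give 16.
- For: ring A needs only three oxygens at the outset, so the Elbs step and three of the four benzyl groups disappear, and the oxidant is the electrode. In step count and protecting-group economy this is the strongest of all four plans.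
- Against: two ring carbons are ortho to the acyl group and within reach of the enol oxygen. Attack at the desired one is a 1,6-addition at a carbon flanked by the acyl-bearing carbon and a quinone carbonyl, while attack at the other is a 1,4-addition and gives regioisomer A13. A10 is itself a catechol with one more oxygen donor than A11, so it should be oxidised at least as easily and over-oxidation is likely. The enol oxygen is a weak nucleophile, and water or the enol carbon can compete.
- Comparison: in the chosen route O1 is on ring A from the first step, and ring closure is a hemiacetal formation with no regiochemical choice.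

Key step: step 8

## Route

Step 1
Reactants: 1 1-(2,3,4-trihydroxyphenyl)ethanone (gallacetophenone); 2 benzyl bromide
Product: 3 1-[3,4-bis(benzyloxy)-2-hydroxyphenyl]ethanone
Conditions: BnBr (2.1 equiv), K2CO3 (2.2 equiv), acetone, reflux
Reagents that add atoms: benzyl bromide (second equivalent of 2), BrCc1ccccc1
Why: Twofold Williamson ether synthesis that consumes two equivalents of 2, one for each new benzyl ether. The 2-hydroxyl is held in a hydrogen bond to the acetyl carbonyl and is the least nucleophilic, so with a mild base the 4-oxygen (the most acidic, para to the acetyl group) and then the 3-oxygen should be alkylated and the chelated phenol left free.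

Step 2
Reactants: 3 1-[3,4-bis(benzyloxy)-2-hydroxyphenyl]ethanone
Product: 5 1-[3,4-bis(benzyloxy)-2,5-dihydroxyphenyl]ethanone, via aryl potassium sulfate 4 (not isolated)
Conditions: K2S2O8, aq. KOH, pyridine, 0 °C to rt; then 2 M HCl, Na2SO3, 70 °C
Reagents that add atoms: dipotassium peroxodisulfate (K2S2O8), [K+].[K+].[O-]S(=O)(=O)OOS(=O)(=O)[O-]
Why: Elbs persulfate oxidation; the phenolate of 3 attacks the peroxide oxygen through its para carbon C5, which is open, giving sulfate 4, and acid hydrolysis of the sulfate ester frees the hydroquinone. Unchanged 3 can be extracted before the hydrolysis and recycled.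

Step 3
Reactants: 5 1-[3,4-bis(benzyloxy)-2,5-dihydroxyphenyl]ethanone
Product: 6 1-[3,4-bis(benzyloxy)-2-hydroxy-5-methoxyphenyl]ethanone
Conditions: MeI (1.05 equiv), K2CO3 (1.1 equiv), acetone, rt
Reagents that add atoms: iodomethane, CI
Why: Williamson ether synthesis; the 5-hydroxyl is not chelated and should react first with one equivalent of the alkylating agent, as is usual for 2,5-dihydroxyaryl ketones.

Step 4
Reactants: 6 1-[3,4-bis(benzyloxy)-2-hydroxy-5-methoxyphenyl]ethanone; 2 benzyl bromide
Product: 7 1-[2,3,4-tris(benzyloxy)-5-methoxyphenyl]ethanone
Conditions: BnBr (1.2 equiv), K2CO3, KI (cat.), DMF, 70 °C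
Reagents that add atoms: none
Why: Williamson ether synthesis on the chelated phenol, driven by a polar aprotic solvent and heat. Capping the future O1 keeps alkaline peroxide from cyclising the chalcone and keeps the Lewis acid step from closing a flavanonol.

Step 5
Reactants: 8 3-hydroxy-4,5-dimethoxybenzaldehyde; 2 benzyl bromide
Product: 9 3-(benzyloxy)-4,5-dimethoxybenzaldehyde
Conditions: BnBr (1.1 equiv), K2CO3, DMF, rt
Reagents that add atoms: none
Why: Williamson ether synthesis on the only phenol present; the aldehyde is not enolisable and is inert to carbonate.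

Step 6
Reactants: 7 1-[2,3,4-tris(benzyloxy)-5-methoxyphenyl]ethanone; 9 3-(benzyloxy)-4,5-dimethoxybenzaldehyde
Product: 11 (2E)-3-[3-(benzyloxy)-4,5-dimethoxyphenyl]-1-[2,3,4-tris(benzyloxy)-5-methoxyphenyl]prop-2-en-1-one, via aldol adduct 10 (not isolated)
Conditions: 50% aq. KOH, EtOH–THF, rt
Reagents that add atoms: none
Why: Claisen–Schmidt condensation; the enolate of 7 adds to the non-enolisable aldehyde 9 and E1cB loss of hydroxide from aldol 10 gives the conjugated enone, with the E geometry favoured thermodynamically.

Step 7
Reactants: 11 (2E)-3-[3-(benzyloxy)-4,5-dimethoxyphenyl]-1-[2,3,4-tris(benzyloxy)-5-methoxyphenyl]prop-2-en-1-one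
Product: 12 trans-{3-[3-(benzyloxy)-4,5-dimethoxyphenyl]oxiran-2-yl}[2,3,4-tris(benzyloxy)-5-methoxyphenyl]methanone (racemic; 2R,3S enantiomer drawn)
Conditions: 30% H2O2, aq. NaOH, MeOH–THF, 0 °C to rt
Reagents that add atoms: hydrogen peroxide, OO
Why: Weitz–Scheffer nucleophilic epoxidation; hydroperoxide adds to the β-carbon and the enolate displaces hydroxide from oxygen. Free rotation in the enolate intermediate leads to the more stable trans epoxide, so the relative configuration is set by the substrate, and the nucleophilic oxidant leaves the electron-rich arenes alone.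

Step 8
Reactants: 12 trans-{3-[3-(benzyloxy)-4,5-dimethoxyphenyl]oxiran-2-yl}[2,3,4-tris(benzyloxy)-5-methoxyphenyl]methanone
Product: 13 2-[3-(benzyloxy)-4,5-dimethoxyphenyl]-3-oxo-3-[2,3,4-tris(benzyloxy)-5-methoxyphenyl]propanal (racemic; enolisable)
Conditions: BF3·OEt2 (1.5 equiv), CH2Cl2, 0 °C to rt, 15–30 min; ice-water quench
Reagents that add atoms: none
Why: BF3 binds the epoxide oxygen and the C–O bond at the carbon bearing ring B lengthens, because that carbon is benzylic whereas the other epoxide carbon lies next to the carbonyl and cannot carry positive charge. As the bond breaks, the aroyl group on the neighbouring carbon moves across with its bonding electron pair and the boron-bound oxygen left behind collapses to the formyl group, which creates the C3–C4 bond of 13. The closest known reaction type is the Lewis acid rearrangement of trans-chalcone oxides to α-formyl deoxybenzoins, a semipinacol-type rearrangement with acyl migration that is established for 2'-benzyloxy substrates. No ring is closed. The one new stereocentre (the future C3) is not controlled and need not be, because it is enolisable and becomes trigonal in 16. Three selectivities are needed: opening at the benzylic carbon, which the carbonyl secures by destabilising the other cation; acyl in preference to hydride migration, which follows from the higher migratory aptitude of acyl groups here (a hydride shift would give a 1,2-diketone); and no capture of the cationic carbon by the 2'-benzyloxy oxygen or by fluoride, which a non-coordinating solvent, low temperature and short reaction time should prevent. Because the 4'-methoxy group is flanked on both sides and its neighbours are meta to the reacting carbon, ring B is a weaker donor than a simple 4-methoxyphenyl group, so the shift is expected to be nearly concerted with ring opening, and CH2Cl2 is used instead of ether to keep the Lewis acid strong.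

Step 9
Reactants: 13 2-[3-(benzyloxy)-4,5-dimethoxyphenyl]-3-oxo-3-[2,3,4-tris(benzyloxy)-5-methoxyphenyl]propanal
Product: 16 7,8-dihydroxy-3-(3-hydroxy-4,5-dimethoxyphenyl)-6-methoxy-4H-chromen-4-one (target), via tetraphenol keto aldehyde 14 (not isolated), via 2-hydroxyisoflavanone hemiacetal 15 (not isolated)
Conditions: H2 (1 atm), 10% Pd/C, EtOAc–MeOH, rt; filter under argon; then conc. HCl (cat.), MeOH, 50 °C
Reagents that add atoms: none
Why: Hydrogenolysis cleaves the four aryl benzyl ethers, and the freed C8a phenol of 14 adds to the aldehyde (6-exo-trig) to give hemiacetal 15. Acid-catalysed dehydration, driven by conjugation with the pyranone carbonyl, then gives 16. Holding C2 as a hemiacetal under neutral conditions and adding acid only after the catalyst is removed keeps the C2=C3 double bond away from hydrogen.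

## Compound list

1 | 1-(2,3,4-trihydroxyphenyl)ethanone (gallacetophenone) | CC(=O)c1ccc(O)c(O)c1O | starting material
2 | benzyl bromide | BrCc1ccccc1 | starting material
3 | 1-[3,4-bis(benzyloxy)-2-hydroxyphenyl]ethanone | CC(=O)c1ccc(OCc2ccccc2)c(OCc2ccccc2)c1O | intermediate
4 | potassium 5-acetyl-2,3-bis(benzyloxy)-4-hydroxyphenyl sulfate | CC(=O)c1cc(OS(=O)(=O)[O-])c(OCc2ccccc2)c(OCc2ccccc2)c1O.[K+] | intermediate
5 | 1-[3,4-bis(benzyloxy)-2,5-dihydroxyphenyl]ethanone | CC(=O)c1cc(O)c(OCc2ccccc2)c(OCc2ccccc2)c1O | intermediate
6 | 1-[3,4-bis(benzyloxy)-2-hydroxy-5-methoxyphenyl]ethanone | CC(=O)c1cc(OC)c(OCc2ccccc2)c(OCc2ccccc2)c1O | intermediate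
7 | 1-[2,3,4-tris(benzyloxy)-5-methoxyphenyl]ethanone | CC(=O)c1cc(OC)c(OCc2ccccc2)c(OCc2ccccc2)c1OCc1ccccc1 | intermediate
8 | 3-hydroxy-4,5-dimethoxybenzaldehyde | COc1cc(C=O)cc(O)c1OC | starting material
9 | 3-(benzyloxy)-4,5-dimethoxybenzaldehyde | COc1cc(C=O)cc(OCc2ccccc2)c1OC | intermediate
10 | 3-[3-(benzyloxy)-4,5-dimethoxyphenyl]-3-hydroxy-1-[2,3,4-tris(benzyloxy)-5-methoxyphenyl]propan-1-one (racemic) | COc1cc(C(=O)CC(O)c2cc(OCc3ccccc3)c(OC)c(OC)c2)c(OCc2ccccc2)c(OCc2ccccc2)c1OCc1ccccc1 | intermediate
11 | (2E)-3-[3-(benzyloxy)-4,5-dimethoxyphenyl]-1-[2,3,4-tris(benzyloxy)-5-methoxyphenyl]prop-2-en-1-one | COc1cc(C(=O)/C=C/c2cc(OCc3ccccc3)c(OC)c(OC)c2)c(OCc2ccccc2)c(OCc2ccccc2)c1OCc1ccccc1 | intermediate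
12 | trans-{3-[3-(benzyloxy)-4,5-dimethoxyphenyl]oxiran-2-yl}[2,3,4-tris(benzyloxy)-5-methoxyphenyl]methanone (racemic; 2R,3S enantiomer drawn) | COc1cc(C(=O)[C@@H]2O[C@H]2c2cc(OCc3ccccc3)c(OC)c(OC)c2)c(OCc2ccccc2)c(OCc2ccccc2)c1OCc1ccccc1 | intermediate
13 | 2-[3-(benzyloxy)-4,5-dimethoxyphenyl]-3-oxo-3-[2,3,4-tris(benzyloxy)-5-methoxyphenyl]propanal (racemic; enolisable) | COc1cc(C(=O)C(C=O)c2cc(OCc3ccccc3)c(OC)c(OC)c2)c(OCc2ccccc2)c(OCc2ccccc2)c1OCc1ccccc1 | intermediate
14 | 2-(3-hydroxy-4,5-dimethoxyphenyl)-3-oxo-3-(2,3,4-trihydroxy-5-methoxyphenyl)propanal (racemic; enolisable) | COc1cc(C(=O)C(C=O)c2cc(O)c(OC)c(OC)c2)c(O)c(O)c1O | intermediate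
15 | 2,7,8-trihydroxy-3-(3-hydroxy-4,5-dimethoxyphenyl)-6-methoxy-2,3-dihydro-4H-chromen-4-one (mixture of diastereomers) | COc1cc2c(c(O)c1O)OC(O)C(c1cc(O)c(OC)c(OC)c1)C2=O | intermediate
16 | 7,8-dihydroxy-3-(3-hydroxy-4,5-dimethoxyphenyl)-6-methoxy-4H-chromen-4-one | COc1cc2c(=O)c(-c3cc(O)c(OC)c(OC)c3)coc2c(O)c1O | target

## Step count and least certain steps

Total step count: 9. Longest linear sequence: 8 steps (steps 1–4 and 6–9); the ring B branch is step 5.

**Step 8 (key step).** The most likely failure is slow or unselective ionisation, because ring B stabilises the benzylic position less than a simple 4-methoxyphenyl group would. That gives time for fluoride capture of the cationic carbon, for participation of the 2'-benzyloxy oxygen with loss of benzyl and closure to a flavanonol, and for loss of the formyl group from the product during a long reaction or work-up. The fallback sets out from chalcone 11 and uses an oxidative 1,2-aryl shift instead of the acyl shift. Tl(NO3)3·3H2O (trivalent thallium) in MeOH–HC(OMe)3 at rt adds methanol to the β-carbon and thallium to the α-carbon. Ring B then migrates to the α-carbon as monovalent thallium departs, and the oxocarbenium ion is trapped as the dimethyl acetal 2-[3-(benzyloxy)-4,5-dimethoxyphenyl]-3,3-dimethoxy-1-[2,3,4-tris(benzyloxy)-5-methoxyphenyl]propan-1-one F1, which holds the same C2–C3(ring B)–C4 chain with C2 as an acetal. Hydrogenolysis (H2, Pd/C) gives the tetraphenol acetal 2-(3-hydroxy-4,5-dimethoxyphenyl)-3,3-dimethoxy-1-(2,3,4-trihydroxy-5-methoxyphenyl)propan-1-one F2, and HCl in MeOH closes the ring with loss of methanol. The fallback comes back to the route at 16.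

**Step 2.** Elbs oxidations typically stop at partial conversion and are accompanied by oxidative degradation. The dibenzylated phenolate may dissolve poorly, and hot acid during sulfate hydrolysis may start to remove benzyl ethers. The fallback sets out from 3. Bromination para to the free phenol (N-bromosuccinimide, MeCN, 0 °C) gives 1-[3,4-bis(benzyloxy)-5-bromo-2-hydroxyphenyl]ethanone F3. Ullmann-type methoxylation (NaOMe, CuBr cat., MeOH–DMF, 110 °C) then replaces bromine by methoxy. The fallback comes back at 6 and bypasses 5 and step 3.

**Step 9.** Possible problems are over-reduction of the aldehyde or its enol, incomplete cleavage of the crowded benzyl ethers, and air oxidation of the catechol once it is free. The fallback sets out from 13 and removes the benzyl groups without hydrogen: BCl3 with pentamethylbenzene as cation scavenger in CH2Cl2 at −78 °C, then methanol quench, gentle warming and aqueous work-up. The acid generated closes and dehydrates through 14 and 15, and the fallback comes back at 16. The low temperature is needed to spare the methyl ethers. No new compound is made.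

**Step 1.** Selectivity rests only on the hydrogen bond of the 2-hydroxyl, so over-alkylation to the tribenzyl ether or mixtures of mono- and dibenzyl ethers may result. The fallback sets out from 1. Exhaustive benzylation (three equivalents of 2 or more, K2CO3, DMF, 70 °C) gives 1-[2,3,4-tris(benzyloxy)phenyl]ethanone F4. MgBr2·OEt2 in toluene–Et2O with warming then cleaves only the benzyl ether ortho to the carbonyl, through a six-membered magnesium chelate. The fallback comes back at 3.

**Step 7.** Conjugate addition of hydroperoxide may be slow because the electron-rich ring B deactivates the β-carbon, and long exposure to alkaline peroxide invites retro-aldol cleavage. The fallback sets out from 7 and builds the epoxide by a Darzens condensation. α-Bromination (CuBr2, divalent copper, EtOAc–CHCl3, reflux) gives 2-bromo-1-[2,3,4-tris(benzyloxy)-5-methoxyphenyl]ethanone F5. Reaction of F5 with aldehyde 9 (NaOMe, MeOH–THF, 0 °C) should give the trans glycidic ketone. The fallback comes back at 12.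

## Further compounds

F1 | step 8 | 2-[3-(benzyloxy)-4,5-dimethoxyphenyl]-3,3-dimethoxy-1-[2,3,4-tris(benzyloxy)-5-methoxyphenyl]propan-1-one (racemic) | COc1cc(C(=O)C(C(OC)OC)c2cc(OCc3ccccc3)c(OC)c(OC)c2)c(OCc2ccccc2)c(OCc2ccccc2)c1OCc1ccccc1
F2 | step 8 | 2-(3-hydroxy-4,5-dimethoxyphenyl)-3,3-dimethoxy-1-(2,3,4-trihydroxy-5-methoxyphenyl)propan-1-one (racemic) | COc1cc(C(=O)C(C(OC)OC)c2cc(O)c(OC)c(OC)c2)c(O)c(O)c1O
F3 | step 2 | 1-[3,4-bis(benzyloxy)-5-bromo-2-hydroxyphenyl]ethanone | CC(=O)c1cc(Br)c(OCc2ccccc2)c(OCc2ccccc2)c1O
F0 | step 9 | none | none
F4 | step 1 | 1-[2,3,4-tris(benzyloxy)phenyl]ethanone | CC(=O)c1ccc(OCc2ccccc2)c(OCc2ccccc2)c1OCc1ccccc1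
F5 | step 7 | 2-bromo-1-[2,3,4-tris(benzyloxy)-5-methoxyphenyl]ethanone | COc1cc(C(=O)CBr)c(OCc2ccccc2)c(OCc2ccccc2)c1OCc1ccccc1
A1 | alternative 1 | 6-[2-(3-benzyloxy-4,5-dimethoxyphenyl)-1-(tert-butyldimethylsilyloxy)ethyl]-4-methoxy-2,3-di(propan-2-yloxy)phenol (racemic) | COc1cc(C(O[Si](C)(C)C(C)(C)C)Cc2cc(OCc3ccccc3)c(OC)c(OC)c2)c(O)c(OC(C)C)c1OC(C)C
A2 | alternative 1 | 4-[(1E)-4-(3-benzyloxy-4,5-dimethoxyphenyl)-3-(tert-butyldimethylsilyloxy)but-1-enyl]-4-methoxy-2,3-di(propan-2-yloxy)cyclobut-2-en-1-one (mixture of diastereomers) | COC1(/C=C/C(O[Si](C)(C)C(C)(C)C)Cc2cc(OCc3ccccc3)c(OC)c(OC)c2)C(=O)C(OC(C)C)=C1OC(C)C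
A3 | alternative 1 | 3,4-di(propan-2-yloxy)cyclobut-3-ene-1,2-dione (diisopropyl squarate) | CC(C)OC1=C(OC(C)C)C(=O)C1=O
A4 | alternative 1 | (3Z,5E)-8-(3-benzyloxy-4,5-dimethoxyphenyl)-7-(tert-butyldimethylsilyloxy)-4-methoxy-2,3-di(propan-2-yloxy)octa-1,3,5-trien-1-one (dienylketene from ring opening of A2; racemic) | O=C=C(OC(C)C)/C(OC(C)C)=C(OC)\C=C\C(O[Si](C)(C)C(C)(C)C)Cc1cc(OCc2ccccc2)c(OC)c(OC)c1
A5 | alternative 2 | 7,8-bis(benzyloxy)-3-(3-benzyloxy-4,5-dimethoxyphenyl)-6-methoxychroman-4-one (racemic) | COc1cc2c(c(OCc3ccccc3)c1OCc1ccccc1)OCC(c1cc(OCc3ccccc3)c(OC)c(OC)c1)C2=O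
A6 | alternative 2 | 2,3-bis(benzyloxy)-6-iodo-4-methoxyphenol | COc1cc(I)c(O)c(OCc2ccccc2)c1OCc1ccccc1
A7 | alternative 2 | carbon monoxide | [C-]#[O+]
A8 | alternative 2 | 2-[1-(3-benzyloxy-4,5-dimethoxyphenyl)ethenyl]-4,4,5,5-tetramethyl-1,3,2-dioxaborolane | C=C(B1OC(C)(C)C(C)(C)O1)c1cc(OCc2ccccc2)c(OC)c(OC)c1
A9 | alternative 2 | 1-[3,4-bis(benzyloxy)-2-hydroxy-5-methoxyphenyl]-2-(3-benzyloxy-4,5-dimethoxyphenyl)prop-2-en-1-one | C=C(C(=O)c1cc(OC)c(OCc2ccccc2)c(OCc2ccccc2)c1O)c1cc(OCc2ccccc2)c(OC)c(OC)c1
A10 | alternative 3 | 3-(3-benzyloxy-4,5-dimethoxyphenyl)-7,8-dihydroxy-6-methoxychromen-4-one | COc1cc2c(=O)c(-c3cc(OCc4ccccc4)c(OC)c(OC)c3)coc2c(O)c1O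
A11 | alternative 3 | 2-(3-benzyloxy-4,5-dimethoxyphenyl)-3-(3,4-dihydroxy-5-methoxyphenyl)-3-oxopropanal (racemic; enolisable) | COc1cc(C(=O)C(C=O)c2cc(OCc3ccccc3)c(OC)c(OC)c2)cc(O)c1O
A12 | alternative 3 | 2-(3-benzyloxy-4,5-dimethoxyphenyl)-3-(5-methoxy-3,4-dioxocyclohexa-1,5-dien-1-yl)-3-oxopropanal (racemic; enolisable) | COC1=CC(C(=O)C(C=O)c2cc(OCc3ccccc3)c(OC)c(OC)c2)=CC(=O)C1=O
A13 | alternative 3 | 3-(3-benzyloxy-4,5-dimethoxyphenyl)-6,7-dihydroxy-8-methoxychromen-4-one | COc1c(O)c(O)cc2c(=O)c(-c3cc(OCc4ccccc4)c(OC)c(OC)c3)coc12
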